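**Plan**
- Retrosynthesis: both carbinol C–H bonds are cut back to aryl ketones. The oxolane is cut at O1–C5 and C2–C3 together, which excises formaldehyde and leaves a 2-substituted cyclopropyl aryl ketone. The two aryl–CO bonds are then cut to a cyclopropane-1,2-dicarboxylic acid and two aryl Grignard units.
- Enabling feature: C-5 is an unsubstituted ring CH2 on oxygen, and C-3 lies α to a benzylic carbinol carbon that can be raised to an aroyl ketone. C-5, C-4 and C-3 therefore map onto an acceptor cyclopropane whose C3–C5 bond an iodide can cut at CH2.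
- Forward: the C2-symmetric 1,2-diaroylcyclopropane is built in two directions, the symmetry is broken by reducing one ketone, and the silylated cyclopropyl ketone is expanded by formaldehyde to the oxolane. The second ketone is then reduced and the protecting groups are removed.
- Stereochemistry: C-4 comes from the (1S,2S)-diacid, the S carbinol from a reduction with the R catalyst, C-3 is set trans under thermodynamic control in the ring expansion, and the R carbinol comes from a reduction with the S catalyst.

Key step: step 5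

Remark: (1S,2S)-cyclopropane-1,2-dicarboxylic acid is assumed to be bought as the resolved acid. Ar = 4-(benzyloxy)-3-methoxyphenyl. Oxolane atoms are numbered O1, C2, C3, C4, C5, with C-3 carrying the aroyl group (later the R carbinol) and C-4 the S carbinol.

**Step 1**
Reactants: 1 (1S,2S)-cyclopropane-1,2-dicarboxylic acid
Product: 3 (1S,2S)-N1,N2-dimethoxy-N1,N2-dimethylcyclopropane-1,2-dicarboxamide, via diacid dichloride 2 (not isolated)
Conditions: (COCl)2 (2.4 equiv), cat. DMF, CH2Cl2, 0 → 23 °C; then MeNHOMe·HCl (2.4 equiv), pyridine, CH2Cl2, 0 °C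
Reagents that add atoms: N,O-dimethylhydroxylamine hydrochloride CNOC.Cl (two equivalents, one per carboxyl group); oxalyl chloride ClC(=O)C(Cl)=O (chlorine of 2 only)
Why: Standard acid chloride formation and amidation on both carboxyl groups at once; the trans-cyclopropane cannot close to an anhydride and its ring hydrogens do not epimerize.

**Step 2**
Reactants: 3 bis-Weinreb amide; 4 1-(benzyloxy)-4-bromo-2-methoxybenzene (2 equiv, one per amide group)
Product: 6 [(1S,2S)-cyclopropane-1,2-diyl]bis{[4-(benzyloxy)-3-methoxyphenyl]methanone}, via arylmagnesium bromide 5 (not isolated)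
Conditions: 4 (2.4 equiv), Mg turnings (2.6 equiv), THF, 40 °C; then 3 (1.0 equiv), THF, 0 → 23 °C; aq. NH4Cl
Reagents that add atoms: 1-(benzyloxy)-4-bromo-2-methoxybenzene COc1cc(Br)ccc1OCc1ccccc1 (the second equivalent of 4, which supplies the second aryl group); magnesium [Mg] (in 5 only)
Why: Two-directional Weinreb ketone synthesis in which two equivalents of Grignard reagent 5 add, one to each amide group; the stable magnesium chelates stop each end at the ketone stage and the ring stereocenters are untouched.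

**Step 3**
Reactants: 6 diketone
Product: 7 [4-(benzyloxy)-3-methoxyphenyl][(1S,2S)-2-{(S)-[4-(benzyloxy)-3-methoxyphenyl](hydroxy)methyl}cyclopropyl]methanone
Conditions: (R)-1-methyl-3,3-diphenyltetrahydro-1H,3H-pyrrolo[1,2-c][1,3,2]oxazaborole [(R)-Me-CBS, C18H20BNO, 20 mol%], catecholborane (1.0 equiv), toluene, −78 °C; MeOH, aq. NaHCO3
Reagents that add atoms: none
Why: Corey–Bakshi–Shibata reduction with one hydride equivalent; the two ketones are homotopic so only one mono-alcohol can form, the aryl group should take the large-group role so that the R catalyst gives the S carbinol, and the product should be reduced more slowly because it has lost the activating second aroyl group.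

**Step 4**
Reactants: 7 hydroxy ketone
Product: 8 [4-(benzyloxy)-3-methoxyphenyl][(1S,2S)-2-{(S)-[4-(benzyloxy)-3-methoxyphenyl][(tert-butyldimethylsilyl)oxy]methyl}cyclopropyl]methanone
Conditions: TBSCl, imidazole, DMF, 23 → 40 °C
Reagents that add atoms: tert-butyldimethylsilyl chloride CC(C)(C)[Si](C)(C)Cl
Why: Routine silylation of a secondary benzylic alcohol under non-acidic conditions, which spares the acid-sensitive cyclopropylcarbinol and masks the hydroxyl for the ring expansion.

**Step 5**
Reactants: 8 silylated cyclopropyl ketone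
Product: 12 [4-(benzyloxy)-3-methoxyphenyl][(3R,4R)-4-{(S)-[4-(benzyloxy)-3-methoxyphenyl][(tert-butyldimethylsilyl)oxy]methyl}oxolan-3-yl]methanone, via γ-iodo magnesium enolate 9 (not isolated), via magnesium iodo aldolate 10 (not isolated), via cis-oxolane epimer 11 (not isolated)
Conditions: MgI2 (1.5 equiv), (CH2O)n (5 equiv), THF, 70 °C, sealed tube; then DBU (1 equiv), 40 °C
Reagents that add atoms: formaldehyde C=O (from paraformaldehyde); magnesium iodide [Mg+2].[I-].[I-] (iodine and magnesium of 9 and 10 only)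
Why: Proposed new method: MgI2 binds the aroyl oxygen, iodide opens the cyclopropane by SN2 attack at the unsubstituted CH2 to give the γ-iodo magnesium Z-enolate 9, whose aldol addition to monomeric formaldehyde makes the C2–C3 bond (aldolate 10); the alkoxide then displaces the primary iodide and makes the O1–C5 bond, so the cyclopropane is traded for the oxolane in a formal [3+2] ring expansion. The closest known reaction types are the metal-iodide-promoted ring expansion of cyclopropyl ketones and spirocyclopropyl oxindoles with aldimines to pyrrolidines and the iodide-induced ring-opening aldol reaction of aryl cyclopropyl ketones with aldehydes; the oxygen version should follow because attack of an alkoxide on a primary iodide five atoms away is fast once DBU frees the aldolate from magnesium. The oxolane is the only ring closed, and it closes 5-exo-tet. C-4 keeps all four of its bonds and carries the configuration of the diacid through unchanged, while the new stereocenter C-3 lies α to the aroyl group and is set under thermodynamic control by C-4, DBU equilibrating the cis epimer 11 to the trans isomer 12 in which the two branched substituents avoid each other. The step needs iodide to attack CH2 and not the substituted ring carbon, which the branched, β-oxygenated side chain secures by making that carbon neopentyl-like and inductively deactivated; it also needs the benzylic carbinol carbon to stay intact, which the bulky silyl ether (a poor ligand for MgI2) and the absence of an acidic hydrogen at C-4 secure.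

**Step 6**
Reactants: 12 oxolanyl aryl ketone
Product: 13 (R)-[4-(benzyloxy)-3-methoxyphenyl][(3R,4R)-4-{(S)-[4-(benzyloxy)-3-methoxyphenyl][(tert-butyldimethylsilyl)oxy]methyl}oxolan-3-yl]methanol
Conditions: (S)-Me-CBS (C18H20BNO, 30 mol%), BH3·SMe2 (1.0 equiv), THF, −20 °C; MeOH, then aq. NH4Cl
Reagents that add atoms: none
Why: Corey–Bakshi–Shibata reduction under catalyst control, the S catalyst delivering hydride so that the aryl ketone gives the R carbinol; this is the anti-Felkin sense at C-3 (C-4 as the large group), so reagent control and not substrate control is relied on.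

**Step 7**
Reactants: 13 silyl ether
Product: 14 (R)-[4-(benzyloxy)-3-methoxyphenyl][(3R,4R)-4-{(S)-[4-(benzyloxy)-3-methoxyphenyl](hydroxy)methyl}oxolan-3-yl]methanol
Conditions: n-Bu4NF, THF, 0 → 23 °C; aq. NH4Cl
Reagents that add atoms: none
Why: Fluoride cleavage of the secondary silyl ether while the phenols are still benzylated, so that no phenoxide can expel the benzylic oxygen as a quinone methide.

**Step 8**
Reactants: 14 bis(benzyl ether) diol
Product: 15 (R)-[(3R,4R)-4-[(S)-hydroxy(4-hydroxy-3-methoxyphenyl)methyl]oxolan-3-yl](4-hydroxy-3-methoxyphenyl)methanol (target)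
Conditions: H2 (1 atm), Pd/C, EtOAc, 23 °C
Reagents that add atoms: none
Why: Hydrogenolysis of the two aryl benzyl ethers under neutral conditions, stopped after two equivalents of hydrogen, should be much faster than cleavage of the secondary benzylic C–OH bonds in the absence of acid.

**Compound list**
1 | (1S,2S)-cyclopropane-1,2-dicarboxylic acid | O=C(O)[C@H]1C[C@@H]1C(=O)O | starting material
2 | (1S,2S)-cyclopropane-1,2-dicarbonyl dichloride | O=C(Cl)[C@H]1C[C@@H]1C(=O)Cl | intermediate
3 | (1S,2S)-N1,N2-dimethoxy-N1,N2-dimethylcyclopropane-1,2-dicarboxamide | CON(C)C(=O)[C@H]1C[C@@H]1C(=O)N(C)OC | intermediate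
4 | 1-(benzyloxy)-4-bromo-2-methoxybenzene | COc1cc(Br)ccc1OCc1ccccc1 | starting material
5 | [4-(benzyloxy)-3-methoxyphenyl]magnesium bromide | COc1cc([Mg]Br)ccc1OCc1ccccc1 | intermediate
6 | [(1S,2S)-cyclopropane-1,2-diyl]bis{[4-(benzyloxy)-3-methoxyphenyl]methanone} | COc1cc(C(=O)[C@H]2C[C@@H]2C(=O)c2ccc(OCc3ccccc3)c(OC)c2)ccc1OCc1ccccc1 | intermediate
7 | [4-(benzyloxy)-3-methoxyphenyl][(1S,2S)-2-{(S)-[4-(benzyloxy)-3-methoxyphenyl](hydroxy)methyl}cyclopropyl]methanone | COc1cc([C@@H](O)[C@H]2C[C@@H]2C(=O)c2ccc(OCc3ccccc3)c(OC)c2)ccc1OCc1ccccc1 | intermediate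
8 | [4-(benzyloxy)-3-methoxyphenyl][(1S,2S)-2-{(S)-[4-(benzyloxy)-3-methoxyphenyl][(tert-butyldimethylsilyl)oxy]methyl}cyclopropyl]methanone | COc1cc([C@@H](O[Si](C)(C)C(C)(C)C)[C@H]2C[C@@H]2C(=O)c2ccc(OCc3ccccc3)c(OC)c2)ccc1OCc1ccccc1 | intermediate
9 | iodomagnesium Z-enolate of (3S,4S)-1,4-bis[4-(benzyloxy)-3-methoxyphenyl]-4-[(tert-butyldimethylsilyl)oxy]-3-(iodomethyl)butan-1-one | COc1cc([C@@H](O[Si](C)(C)C(C)(C)C)[C@@H](CI)/C=C(\O[Mg]I)c2ccc(OCc3ccccc3)c(OC)c2)ccc1OCc1ccccc1 | intermediate
10 | iodomagnesium alkoxide of (3S,4S)-1,4-bis[4-(benzyloxy)-3-methoxyphenyl]-4-[(tert-butyldimethylsilyl)oxy]-2-(hydroxymethyl)-3-(iodomethyl)butan-1-one (both C-2 epimers) | COc1cc([C@@H](O[Si](C)(C)C(C)(C)C)[C@@H](CI)C(CO[Mg]I)C(=O)c2ccc(OCc3ccccc3)c(OC)c2)ccc1OCc1ccccc1 | intermediate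
11 | [4-(benzyloxy)-3-methoxyphenyl][(3S,4R)-4-{(S)-[4-(benzyloxy)-3-methoxyphenyl][(tert-butyldimethylsilyl)oxy]methyl}oxolan-3-yl]methanone (cis) | COc1cc([C@@H](O[Si](C)(C)C(C)(C)C)[C@H]2COC[C@H]2C(=O)c2ccc(OCc3ccccc3)c(OC)c2)ccc1OCc1ccccc1 | intermediate
12 | [4-(benzyloxy)-3-methoxyphenyl][(3R,4R)-4-{(S)-[4-(benzyloxy)-3-methoxyphenyl][(tert-butyldimethylsilyl)oxy]methyl}oxolan-3-yl]methanone (trans) | COc1cc([C@@H](O[Si](C)(C)C(C)(C)C)[C@H]2COC[C@@H]2C(=O)c2ccc(OCc3ccccc3)c(OC)c2)ccc1OCc1ccccc1 | intermediate
13 | (R)-[4-(benzyloxy)-3-methoxyphenyl][(3R,4R)-4-{(S)-[4-(benzyloxy)-3-methoxyphenyl][(tert-butyldimethylsilyl)oxy]methyl}oxolan-3-yl]methanol | COc1cc([C@@H](O[Si](C)(C)C(C)(C)C)[C@H]2COC[C@@H]2[C@@H](O)c2ccc(OCc3ccccc3)c(OC)c2)ccc1OCc1ccccc1 | intermediate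
14 | (R)-[4-(benzyloxy)-3-methoxyphenyl][(3R,4R)-4-{(S)-[4-(benzyloxy)-3-methoxyphenyl](hydroxy)methyl}oxolan-3-yl]methanol | COc1cc([C@@H](O)[C@H]2COC[C@@H]2[C@@H](O)c2ccc(OCc3ccccc3)c(OC)c2)ccc1OCc1ccccc1 | intermediate
15 | (R)-[(3R,4R)-4-[(S)-hydroxy(4-hydroxy-3-methoxyphenyl)methyl]oxolan-3-yl](4-hydroxy-3-methoxyphenyl)methanol | COc1cc([C@@H](O)[C@H]2COC[C@@H]2[C@@H](O)c2ccc(O)c(OC)c2)ccc1O | target

**Count and risks**
Total steps: 8. Longest linear sequence: 8 steps (1 → 15); aryl bromide 4 enters at step 2 in two equivalents.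

Steps most likely to fail:

1. Step 5. The ring opening may be slow or iodide may attack the substituted ring carbon. MgI2 at 70 °C may ionize the benzylic cyclopropylcarbinyl silyl ether. The aldolate may dehydrate to the α-methylene ketone or take up a second formaldehyde before it closes. The fallback uses known chemistry and separates the two bond formations. It sets out from 8: TiCl4 and n-Bu4NI in CH2Cl2 at −78 → 0 °C open the cyclopropane to the titanium enolate (the known ring-opening aldol reaction of aryl cyclopropyl ketones). Monomeric formaldehyde in THF at −78 °C should then give, after work-up, the isolated γ-iodo aldol (3S,4S)-1,4-bis[4-(benzyloxy)-3-methoxyphenyl]-4-[(tert-butyldimethylsilyl)oxy]-2-(hydroxymethyl)-3-(iodomethyl)butan-1-one F1. K2CO3 in MeOH/THF at 23 °C then closes the ring by Williamson etherification and equilibrates C-3, and the route is rejoined at 12.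

2. Step 6. Facial selectivity may be poor because catalyst control has to override the Felkin preference of the α-branched ketone. The fallback sets out from 12: substrate-controlled reduction with LiBH(s-Bu)3 in THF at −78 °C should give the epimeric alcohol (S)-[4-(benzyloxy)-3-methoxyphenyl][(3R,4R)-4-{(S)-[4-(benzyloxy)-3-methoxyphenyl][(tert-butyldimethylsilyl)oxy]methyl}oxolan-3-yl]methanol F2. Mitsunobu inversion (4-nitrobenzoic acid, PPh3, diisopropyl azodicarboxylate, THF, 0 °C) gives the inverted ester (R)-[4-(benzyloxy)-3-methoxyphenyl][(3R,4R)-4-{(S)-[4-(benzyloxy)-3-methoxyphenyl][(tert-butyldimethylsilyl)oxy]methyl}oxolan-3-yl]methyl 4-nitrobenzoate F3, and methanolysis (K2CO3, MeOH) rejoins the route at 13.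

3. Step 3. Over-reduction to the diol and incomplete discrimination between the aryl and cyclopropyl flanks would erode the mono-alcohol. The fallback sets out from 6: both ketones are reduced with (R)-Me-CBS and excess BH3·SMe2 to the C2-symmetric diol (S,S)-[(1S,2S)-cyclopropane-1,2-diyl]bis{[4-(benzyloxy)-3-methoxyphenyl]methanol} F4, which is freed from the minor unsymmetrical isomer by crystallization. Monosilylation of the homotopic hydroxyls (NaH, 1 equiv, then TBSCl, THF) gives (S)-[4-(benzyloxy)-3-methoxyphenyl][(1S,2S)-2-{(S)-[4-(benzyloxy)-3-methoxyphenyl][(tert-butyldimethylsilyl)oxy]methyl}cyclopropyl]methanol F5, and MnO2 in CH2Cl2 oxidizes the free benzylic alcohol to rejoin the route at 8.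

**Further compounds**
F1 | step 5 | (3S,4S)-1,4-bis[4-(benzyloxy)-3-methoxyphenyl]-4-[(tert-butyldimethylsilyl)oxy]-2-(hydroxymethyl)-3-(iodomethyl)butan-1-one (C-2 epimers) | COc1cc([C@@H](O[Si](C)(C)C(C)(C)C)[C@@H](CI)C(CO)C(=O)c2ccc(OCc3ccccc3)c(OC)c2)ccc1OCc1ccccc1
F2 | step 6 | (S)-[4-(benzyloxy)-3-methoxyphenyl][(3R,4R)-4-{(S)-[4-(benzyloxy)-3-methoxyphenyl][(tert-butyldimethylsilyl)oxy]methyl}oxolan-3-yl]methanol | COc1cc([C@@H](O[Si](C)(C)C(C)(C)C)[C@H]2COC[C@@H]2[C@H](O)c2ccc(OCc3ccccc3)c(OC)c2)ccc1OCc1ccccc1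
F3 | step 6 | (R)-[4-(benzyloxy)-3-methoxyphenyl][(3R,4R)-4-{(S)-[4-(benzyloxy)-3-methoxyphenyl][(tert-butyldimethylsilyl)oxy]methyl}oxolan-3-yl]methyl 4-nitrobenzoate | COc1cc([C@@H](O[Si](C)(C)C(C)(C)C)[C@H]2COC[C@@H]2[C@@H](OC(=O)c2ccc(cc2)[N+]([O-])=O)c2ccc(OCc3ccccc3)c(OC)c2)ccc1OCc1ccccc1
F4 | step 3 | (S,S)-[(1S,2S)-cyclopropane-1,2-diyl]bis{[4-(benzyloxy)-3-methoxyphenyl]methanol} | COc1cc([C@@H](O)[C@H]2C[C@@H]2[C@H](O)c2ccc(OCc3ccccc3)c(OC)c2)ccc1OCc1ccccc1
F5 | step 3 | (S)-[4-(benzyloxy)-3-methoxyphenyl][(1S,2S)-2-{(S)-[4-(benzyloxy)-3-methoxyphenyl][(tert-butyldimethylsilyl)oxy]methyl}cyclopropyl]methanol | COc1cc([C@@H](O[Si](C)(C)C(C)(C)C)[C@H]2C[C@@H]2[C@H](O)c2ccc(OCc3ccccc3)c(OC)c2)ccc1OCc1ccccc1
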